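**Retrosynthetic overview**
- The only ring is closed at C1–C2 (ring numbering: C1 = ring C=O, C2 = carbon bearing the exocyclic C7H2–O, C3 = ring =CH, C4 = C–O-tigloyl, C5 = C–isopropyl, C6 = C–OAc). The O4-silylated cyclohexenone comes from an acyclic mixed anhydride of an allenic acid with tiglic acid: a palladium-catalysed insertion of the allene into the anhydride C(acyl)–O bond makes the C1–C2 bond, the enone and the C7–O tiglate in one operation.
- Enabling feature: the 2-(acyloxymethyl)cyclohex-2-en-1-one unit C1(=O)–C2(=C3)–C7H2–O is an acyl group on the central carbon and a carboxylate on the terminal carbon of a C3=C2=C7 allene.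
- Acyclic stereotriad: C5/C6 by an Evans syn-aldol with tert-butyl glyoxylate; C4 by an Evans–Tishchenko reduction of a β-hydroxy ynone (1,3-anti), which also places the acetate on O6.
- Allene by Myers reduction of a primary propargylic alcohol; tert-butyl ester as the latent C1 acid.
- After ring closure only O4 is adjusted (desilylation, tigloylation).

Key step: step 10

Remark: both unsaturated acyl groups of the target are (E)-2-methylbut-2-enoyl (tigloyl); di-tert-butyl L-tartrate, the N-isovaleryl oxazolidinone and the silylated propargyl alcohol are taken as catalogue compounds; TBS = tert-butyldimethylsilyl.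

**Step 1**
Reactants: 1 di-tert-butyl L-tartrate
Product: 2 tert-butyl glyoxylate (tert-butyl 2-oxoacetate)
Conditions: H5IO6, Et2O, rt; distil from P2O5 before use
Reagents that add atoms: none
Why: Malaprade glycol cleavage of the vicinal diol gives two equivalents of the monomeric aldehyde; the stereocentres of 1 are destroyed and none is needed.

**Step 2**
Reactants: 3 (4R)-4-benzyl-3-(3-methylbutanoyl)-1,3-oxazolidin-2-one; 2 tert-butyl glyoxylate
Product: 5 tert-butyl (2R,3R)-3-[(4R)-4-benzyl-2-oxo-1,3-oxazolidine-3-carbonyl]-2-hydroxy-4-methylpentanoate, via dibutylboron Z-enolate 4 (not isolated)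
Conditions: n-Bu2BOTf, iPr2NEt, CH2Cl2, 0 °C; then 2, −78 → 0 °C; pH 7 buffer, MeOH, H2O2
Reagents that add atoms: none
Why: Evans syn-aldol reaction: the Z-enolate reacts through a closed Zimmerman–Traxler chair on the face away from the benzyl group of the (R)-auxiliary, which sets C5 and C6 (5,6-syn, both R in 5).

**Step 3**
Reactants: 5 tert-butyl (2R,3R)-3-[(4R)-4-benzyl-2-oxo-1,3-oxazolidine-3-carbonyl]-2-hydroxy-4-methylpentanoate
Product: 6 tert-butyl (2R,3R)-2-hydroxy-3-[methoxy(methyl)carbamoyl]-4-methylpentanoate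
Conditions: AlMe3, MeONHMe·HCl, CH2Cl2, −20 → 0 °C; aq. HCl work-up
Reagents that add atoms: N,O-dimethylhydroxylamine hydrochloride, CNOC.Cl
Why: Weinreb transamination of an Evans aldol adduct: the aluminium alkoxide of the free β-hydroxyl directs the aluminium amide to the exocyclic imide carbonyl, and the tert-butyl ester is too hindered to compete.

**Step 4**
Reactants: 6 tert-butyl (2R,3R)-2-hydroxy-3-[methoxy(methyl)carbamoyl]-4-methylpentanoate; 7 tert-butyldimethyl(prop-2-yn-1-yloxy)silane
Product: 9 tert-butyl (2R,3R)-7-(TBS-oxy)-2-hydroxy-4-oxo-3-(propan-2-yl)hept-5-ynoate, via lithium acetylide 8 (not isolated)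
Conditions: 7 (3.5 equiv), n-BuLi (3.3 equiv), THF, −78 °C; then 6, −78 → −20 °C; aq. NH4Cl
Reagents that add atoms: none
Why: Weinreb ketone synthesis: after one equivalent is spent on the hydroxyl, the acetylide adds once to give a stable chelated tetrahedral intermediate, and the tert-butyl ester is inert at low temperature.

**Step 5**
Reactants: 9 tert-butyl (2R,3R)-7-(TBS-oxy)-2-hydroxy-4-oxo-3-(propan-2-yl)hept-5-ynoate
Product: 10 tert-butyl (2R,3S,4R)-2-(acetyloxy)-7-(TBS-oxy)-4-hydroxy-3-(propan-2-yl)hept-5-ynoate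
Conditions: MeCHO (10 equiv), SmI2 (0.3 equiv), THF, −10 °C
Reagents that add atoms: acetaldehyde, CC=O
Why: Evans–Tishchenko reduction: the hemiacetal of the C6 hydroxyl with acetaldehyde delivers hydride to the C4 ketone through a samarium-bridged chair, which sets C4 1,3-anti to C6 (hence 4,5-anti), leaves the acetyl group on O6 and frees the C4 hydroxyl.

**Step 6**
Reactants: 10 tert-butyl (2R,3S,4R)-2-(acetyloxy)-7-(TBS-oxy)-4-hydroxy-3-(propan-2-yl)hept-5-ynoate
Product: 11 tert-butyl (2R,3R,4R)-2-(acetyloxy)-4,7-bis(TBS-oxy)-3-(propan-2-yl)hept-5-ynoate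
Conditions: TBSOTf, 2,6-lutidine, CH2Cl2, −78 °C
Reagents that add atoms: tert-butyldimethylsilyl trifluoromethanesulfonate, CC(C)(C)[Si](C)(C)OS(=O)(=O)C(F)(F)F
Why: Silylation of the secondary alcohol with a silyl triflate at low temperature is fast enough to outrun 1,3-acetyl migration (the descriptor at C3 changes only through CIP priorities).

**Step 7**
Reactants: 11 tert-butyl (2R,3R,4R)-2-(acetyloxy)-4,7-bis(TBS-oxy)-3-(propan-2-yl)hept-5-ynoate
Product: 12 tert-butyl (2R,3R,4R)-2-(acetyloxy)-4-(TBS-oxy)-7-hydroxy-3-(propan-2-yl)hept-5-ynoate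
Conditions: camphorsulfonic acid (0.1 equiv), MeOH/CH2Cl2, 0 °C
Reagents that add atoms: none
Why: Acid-catalysed methanolysis removes the unhindered primary silyl ether much faster than the secondary one next to the branched C5, and leaves the acetate and the tert-butyl ester alone.

**Step 8**
Reactants: 12 tert-butyl (2R,3R,4R)-2-(acetyloxy)-4-(TBS-oxy)-7-hydroxy-3-(propan-2-yl)hept-5-ynoate
Product: 15 tert-butyl (2R,3R,4S)-2-(acetyloxy)-4-(TBS-oxy)-3-(propan-2-yl)hepta-5,6-dienoate, via N-sulfonylhydrazine adduct 13 (not isolated), via propargylic diazene 14 (not isolated)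
Conditions: 2-nitrobenzenesulfonylhydrazide, PPh3, DEAD, THF, −15 °C → rt
Reagents that add atoms: none
Why: Myers allene synthesis: Mitsunobu displacement at the primary carbinol, loss of sulfinic acid to the diazene and retro-ene loss of N2 deliver hydrogen to C3 and give the terminal allene without touching C4 (its descriptor changes only through CIP priorities; the terminal allene has no axial chirality).

**Step 9**
Reactants: 15 tert-butyl (2R,3R,4S)-2-(acetyloxy)-4-(TBS-oxy)-3-(propan-2-yl)hepta-5,6-dienoate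
Product: 17 (2R,3R,4S)-2-(acetyloxy)-4-(TBS-oxy)-3-(propan-2-yl)hepta-5,6-dienoic acid, via trimethylsilyl ester 16 (not isolated)
Conditions: TMSOTf, 2,6-lutidine, CH2Cl2, 0 °C → rt; then aqueous work-up at pH 4
Reagents that add atoms: none
Why: Silyl-triflate-mediated cleavage of a tert-butyl ester (alkyl–oxygen fission with loss of isobutene) under buffered, non-protic conditions should spare the silyl ether, the acetate and the allene; the silyl ester hydrolyses on work-up.

**Step 10**
Reactants: 17 (2R,3R,4S)-2-(acetyloxy)-4-(TBS-oxy)-3-(propan-2-yl)hepta-5,6-dienoic acid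
Product: 19 (4S,5R,6R)-6-(acetyloxy)-4-(TBS-oxy)-5-(propan-2-yl)-2-({[(2E)-2-methylbut-2-enoyl]oxy}methyl)cyclohex-2-en-1-one, via mixed tiglic anhydride 18 (not isolated)
Conditions: tigloyl chloride, N-methylmorpholine, THF, −20 °C; then Pd2(dba)3 (2.5 mol %), P(4-MeOC6H4)3 (10 mol %), THF, 50 °C
Reagents that add atoms: (E)-2-methylbut-2-enoyl chloride (tigloyl chloride), C/C=C(\C)C(Cl)=O
Why: Proposed new method: zerovalent palladium should insert into the C1 acyl–oxygen bond of anhydride 18 (the opening step of known palladium-catalysed ketone syntheses from carboxylic anhydrides), the acyl(tiglato)palladium then adds across the distal C2=C7 π-bond of the allene with the acyl group going to the central carbon C2, and the resulting exocyclic π-allylpalladium tiglate (C3–C2–C7) collapses by C–O bond formation at C7, so that the allene is formally inserted into the anhydride C–O bond and the catalyst is regenerated. The closest known reaction type is the palladium-catalysed acylmetalation of allenes with acid chlorides (acyl to the central carbon, π-allyl intermediate captured by a second partner) together with the cyclic carbopalladation of ω-haloallenes; new are the anhydride as acyl donor and internal carboxylate source and the ring-forming variant. The cyclohexenone closes by a 6-exo attack on the sp carbon C2 (the consumed C2=C7 bond stays outside the ring), and the orthogonal C2=C3 bond becomes the ring alkene, whose cis geometry the ring enforces. No stereocentre is formed: C4, C5 and C6 are carried through unchanged under neutral conditions. Four selectivities are needed: cleavage of the C1–O and not the tigloyl–O bond of the anhydride (secured by the inductive activation of C1 by the C6 acetoxy group against a conjugated, α-branched tigloyl carbonyl, and by reversibility of the unproductive insertion), acyl transfer to C2 and not C3 (secured by π-allyl stabilisation, the rule in carbopalladation of allenes), C–O bond formation at C7 and not C3 (secured by the unhindered primary terminus and by conjugation in 19, to which a C3 ester would be funnelled by re-ionisation), and no ionisation at C4 (secured by carrying O4 as a silyl ether and not as an allenylic ester).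

**Step 11**
Reactants: 19 (4S,5R,6R)-6-(acetyloxy)-4-(TBS-oxy)-5-(propan-2-yl)-2-({[(2E)-2-methylbut-2-enoyl]oxy}methyl)cyclohex-2-en-1-one
Product: 20 (4S,5S,6R)-6-(acetyloxy)-4-hydroxy-5-(propan-2-yl)-2-({[(2E)-2-methylbut-2-enoyl]oxy}methyl)cyclohex-2-en-1-one
Conditions: HF·pyridine, pyridine, THF, 0 °C → rt
Reagents that add atoms: none
Why: Buffered fluoride cleavage of the secondary silyl ether should not touch the esters or the enone, and the trans-1,3 arrangement of O4 and O6 prevents acetyl migration (the C5 descriptor changes only through CIP priorities).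

**Step 12**
Reactants: 20 (4S,5S,6R)-6-(acetyloxy)-4-hydroxy-5-(propan-2-yl)-2-({[(2E)-2-methylbut-2-enoyl]oxy}methyl)cyclohex-2-en-1-one
Product: 21 (4S,5S,6R)-6-(acetyloxy)-5-(propan-2-yl)-4-{[(2E)-2-methylbut-2-enoyl]oxy}-2-({[(2E)-2-methylbut-2-enoyl]oxy}methyl)cyclohex-2-en-1-one (target)
Conditions: tigloyl chloride, pyridine, DMAP (cat.), CH2Cl2, 0 °C → rt
Reagents that add atoms: (E)-2-methylbut-2-enoyl chloride (tigloyl chloride), C/C=C(\C)C(Cl)=O
Why: Acylation of the secondary allylic alcohol with the acid chloride under nucleophilic catalysis keeps C4 (the C–O bond is not broken) and the stable (E)-acyl geometry, and C6 already sits in its more stable equatorial arrangement trans to the isopropyl group.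

**Compound list**
1 | di-tert-butyl (2R,3R)-2,3-dihydroxybutanedioate (di-tert-butyl L-tartrate) | CC(C)(C)OC(=O)[C@H](O)[C@@H](O)C(=O)OC(C)(C)C | starting material
2 | tert-butyl 2-oxoacetate (tert-butyl glyoxylate) | CC(C)(C)OC(=O)C=O | intermediate
3 | (4R)-4-benzyl-3-(3-methylbutanoyl)-1,3-oxazolidin-2-one | CC(C)CC(=O)N1[C@H](Cc2ccccc2)COC1=O | starting material
4 | (4R)-4-benzyl-3-[(1Z)-1-[(dibutylboranyl)oxy]-3-methylbut-1-en-1-yl]-1,3-oxazolidin-2-one | CC(C)/C=C(\OB(CCCC)CCCC)N1[C@H](Cc2ccccc2)COC1=O | intermediate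
5 | tert-butyl (2R,3R)-3-[(4R)-4-benzyl-2-oxo-1,3-oxazolidine-3-carbonyl]-2-hydroxy-4-methylpentanoate | O=C(N1[C@H](Cc2ccccc2)COC1=O)[C@H](C(C)C)[C@@H](O)C(=O)OC(C)(C)C | intermediate
6 | tert-butyl (2R,3R)-2-hydroxy-3-[methoxy(methyl)carbamoyl]-4-methylpentanoate | CON(C)C(=O)[C@H](C(C)C)[C@@H](O)C(=O)OC(C)(C)C | intermediate
7 | tert-butyldimethyl(prop-2-yn-1-yloxy)silane | C#CCO[Si](C)(C)C(C)(C)C | starting material
8 | {3-[(tert-butyldimethylsilyl)oxy]prop-1-yn-1-yl}lithium | [Li]C#CCO[Si](C)(C)C(C)(C)C | intermediate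
9 | tert-butyl (2R,3R)-7-[(tert-butyldimethylsilyl)oxy]-2-hydroxy-4-oxo-3-(propan-2-yl)hept-5-ynoate | CC(C)(C)[Si](C)(C)OCC#CC(=O)[C@H](C(C)C)[C@@H](O)C(=O)OC(C)(C)C | intermediate
10 | tert-butyl (2R,3S,4R)-2-(acetyloxy)-7-[(tert-butyldimethylsilyl)oxy]-4-hydroxy-3-(propan-2-yl)hept-5-ynoate | CC(C)(C)[Si](C)(C)OCC#C[C@H](O)[C@H](C(C)C)[C@@H](OC(C)=O)C(=O)OC(C)(C)C | intermediate
11 | tert-butyl (2R,3R,4R)-2-(acetyloxy)-4,7-bis[(tert-butyldimethylsilyl)oxy]-3-(propan-2-yl)hept-5-ynoate | CC(C)(C)[Si](C)(C)OCC#C[C@H](O[Si](C)(C)C(C)(C)C)[C@H](C(C)C)[C@@H](OC(C)=O)C(=O)OC(C)(C)C | intermediate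
12 | tert-butyl (2R,3R,4R)-2-(acetyloxy)-4-[(tert-butyldimethylsilyl)oxy]-7-hydroxy-3-(propan-2-yl)hept-5-ynoate | OCC#C[C@H](O[Si](C)(C)C(C)(C)C)[C@H](C(C)C)[C@@H](OC(C)=O)C(=O)OC(C)(C)C | intermediate
13 | tert-butyl (2R,3R,4R)-2-(acetyloxy)-4-[(tert-butyldimethylsilyl)oxy]-7-[1-(2-nitrobenzenesulfonyl)hydrazin-1-yl]-3-(propan-2-yl)hept-5-ynoate | NN(CC#C[C@H](O[Si](C)(C)C(C)(C)C)[C@H](C(C)C)[C@@H](OC(C)=O)C(=O)OC(C)(C)C)S(=O)(=O)c1ccccc1[N+](=O)[O-] | intermediate
14 | tert-butyl (2R,3R,4R)-2-(acetyloxy)-4-[(tert-butyldimethylsilyl)oxy]-7-diazenyl-3-(propan-2-yl)hept-5-ynoate | N=NCC#C[C@H](O[Si](C)(C)C(C)(C)C)[C@H](C(C)C)[C@@H](OC(C)=O)C(=O)OC(C)(C)C | intermediate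
15 | tert-butyl (2R,3R,4S)-2-(acetyloxy)-4-[(tert-butyldimethylsilyl)oxy]-3-(propan-2-yl)hepta-5,6-dienoate | C=C=C[C@H](O[Si](C)(C)C(C)(C)C)[C@H](C(C)C)[C@@H](OC(C)=O)C(=O)OC(C)(C)C | intermediate
16 | trimethylsilyl (2R,3R,4S)-2-(acetyloxy)-4-[(tert-butyldimethylsilyl)oxy]-3-(propan-2-yl)hepta-5,6-dienoate | C=C=C[C@H](O[Si](C)(C)C(C)(C)C)[C@H](C(C)C)[C@@H](OC(C)=O)C(=O)O[Si](C)(C)C | intermediate
17 | (2R,3R,4S)-2-(acetyloxy)-4-[(tert-butyldimethylsilyl)oxy]-3-(propan-2-yl)hepta-5,6-dienoic acid | C=C=C[C@H](O[Si](C)(C)C(C)(C)C)[C@H](C(C)C)[C@@H](OC(C)=O)C(=O)O | intermediate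
18 | (2R,3R,4S)-2-(acetyloxy)-4-[(tert-butyldimethylsilyl)oxy]-3-(propan-2-yl)hepta-5,6-dienoic (2E)-2-methylbut-2-enoic anhydride | C=C=C[C@H](O[Si](C)(C)C(C)(C)C)[C@H](C(C)C)[C@@H](OC(C)=O)C(=O)OC(=O)/C(C)=C/C | intermediate
19 | (4S,5R,6R)-6-(acetyloxy)-4-[(tert-butyldimethylsilyl)oxy]-5-(propan-2-yl)-2-({[(2E)-2-methylbut-2-enoyl]oxy}methyl)cyclohex-2-en-1-one | C/C=C(\C)C(=O)OCC1=C[C@H](O[Si](C)(C)C(C)(C)C)[C@H](C(C)C)[C@@H](OC(C)=O)C1=O | intermediate
20 | (4S,5S,6R)-6-(acetyloxy)-4-hydroxy-5-(propan-2-yl)-2-({[(2E)-2-methylbut-2-enoyl]oxy}methyl)cyclohex-2-en-1-one | C/C=C(\C)C(=O)OCC1=C[C@H](O)[C@H](C(C)C)[C@@H](OC(C)=O)C1=O | intermediate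
21 | (4S,5S,6R)-6-(acetyloxy)-5-(propan-2-yl)-4-{[(2E)-2-methylbut-2-enoyl]oxy}-2-({[(2E)-2-methylbut-2-enoyl]oxy}methyl)cyclohex-2-en-1-one | C/C=C(\C)C(=O)OCC1=C[C@H](OC(=O)/C(C)=C/C)[C@H](C(C)C)[C@@H](OC(C)=O)C1=O | target

**Step count and risks**
Total: 12 steps. Longest linear sequence: 12 steps (1 → 21, steps 1 to 12); oxazolidinone 3 and alkyne 7 enter this line as purchased building blocks at steps 2 and 4, so there is no separate branch.

Steps most likely to fail:

1. Step 10 (Proposed new method). What may go wrong: insertion of palladium on the tigloyl side of the anhydride, decarbonylation of the acylpalladium, β-hydride loss from the π-allyl intermediate instead of C–O bond formation, or disproportionation of the mixed anhydride before it is consumed. Fallback, with the acyl donor and the termination both changed to precedented ones: acid 17 is converted with 1-chloro-N,N,2-trimethylprop-1-en-1-amine (CH2Cl2, 0 °C) into (2R,3R,4S)-2-(acetyloxy)-4-(TBS-oxy)-3-(propan-2-yl)hepta-5,6-dienoyl chloride F1. The known palladium-catalysed acylboration of allenes with acid chlorides (B2pin2, PdCl2(MeCN)2 cat., toluene, 80 °C), run intramolecularly, should give (4S,5R,6R)-6-(acetyloxy)-4-(TBS-oxy)-5-(propan-2-yl)-2-[(4,4,5,5-tetramethyl-1,3,2-dioxaborolan-2-yl)methyl]cyclohex-2-en-1-one F2. Oxidation of the allylboronate (NaBO3·4H2O, THF/H2O, 0 °C) should give (4S,5R,6R)-6-(acetyloxy)-4-(TBS-oxy)-2-(hydroxymethyl)-5-(propan-2-yl)cyclohex-2-en-1-one F3. Acylation of the primary allylic alcohol with tigloyl chloride and pyridine returns to the route at 19.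

2. Step 5. What may go wrong: conjugate addition of the samarium hemiacetal alkoxide to the ynone (closure to a dihydropyranone), single-electron reduction of the ynone, or 1,3-acetyl migration between O6 and O4 on prolonged contact with the catalyst. Fallback, with C4 set by a catalyst instead of by the C6 oxygen: ynone 9 is acetylated (Ac2O, pyridine, cat. DMAP, CH2Cl2, −20 °C) to tert-butyl (2R,3R)-2-(acetyloxy)-7-(TBS-oxy)-4-oxo-3-(propan-2-yl)hept-5-ynoate F4. Noyori transfer hydrogenation of the alkynyl ketone with RuCl[(R,R)-TsDPEN](p-cymene) in iPrOH at rt, whose usual sense of induction should give the (4R)-carbinol, returns to the route at 10.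

3. Step 3. What may go wrong: attack of the aluminium amide on the ring carbonyl of the hindered α-isopropyl imide (ring opening of the auxiliary) or stalling of the exchange. Fallback, through the free acid instead of direct transamination: imide 5 is hydrolysed with LiOH/H2O2 (THF/H2O, 0 °C) to (2R,3R)-4-tert-butoxy-3-hydroxy-4-oxo-2-(propan-2-yl)butanoic acid F5, with recovery of the auxiliary. Amide coupling with MeONHMe·HCl (EDC·HCl, HOBt, N-methylmorpholine, CH2Cl2, 0 °C → rt) returns to the route at 6.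

**Further compounds**
F1 | step 10 | (2R,3R,4S)-2-(acetyloxy)-4-[(tert-butyldimethylsilyl)oxy]-3-(propan-2-yl)hepta-5,6-dienoyl chloride | C=C=C[C@H](O[Si](C)(C)C(C)(C)C)[C@H](C(C)C)[C@@H](OC(C)=O)C(Cl)=O
F2 | step 10 | (4S,5R,6R)-6-(acetyloxy)-4-[(tert-butyldimethylsilyl)oxy]-5-(propan-2-yl)-2-[(4,4,5,5-tetramethyl-1,3,2-dioxaborolan-2-yl)methyl]cyclohex-2-en-1-one | CC1(C)OB(CC2=C[C@H](O[Si](C)(C)C(C)(C)C)[C@H](C(C)C)[C@@H](OC(C)=O)C2=O)OC1(C)C
F3 | step 10 | (4S,5R,6R)-6-(acetyloxy)-4-[(tert-butyldimethylsilyl)oxy]-2-(hydroxymethyl)-5-(propan-2-yl)cyclohex-2-en-1-one | OCC1=C[C@H](O[Si](C)(C)C(C)(C)C)[C@H](C(C)C)[C@@H](OC(C)=O)C1=O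
F4 | step 5 | tert-butyl (2R,3R)-2-(acetyloxy)-7-[(tert-butyldimethylsilyl)oxy]-4-oxo-3-(propan-2-yl)hept-5-ynoate | CC(C)(C)[Si](C)(C)OCC#CC(=O)[C@H](C(C)C)[C@@H](OC(C)=O)C(=O)OC(C)(C)C
F5 | step 3 | (2R,3R)-4-tert-butoxy-3-hydroxy-4-oxo-2-(propan-2-yl)butanoic acid | OC(=O)[C@H](C(C)C)[C@@H](O)C(=O)OC(C)(C)C
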